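At 31.4% of the charged starting material, the target in Monday's flask stops climbing. That level is our mean of the readings at 3.00 h and 8.00 h, and it carries their scatter of 1 percentage point.

the same everywhere: free catalyst 0.2 mol%; temperature 25 °C
- Monday's: starting material 1 M; second substrate 1 equiv; partner 1.1 equiv; the very flask that is asked about, followed so far
- Wednesday's: starting material 1 M; second substrate 2 equiv; partner 1.1 equiv; run made earlier
- flask: starting material 1.0 M; second substrate 1.00 equiv; partner 1.10 equiv; time 10 h

Monday's run (percent of the starting material charged)

| time / h | target / % | starting material / % |
|---|---|---|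
| 0.667 | 25.3 | 77.4 |
| 1.33 | 31.9 | 69.3 |
| 3.00 | 32.0 | 66.3 |
| 8.00 | 30.8 | 67.1 |

Wednesday's run (percent of the starting material charged)

| time / min | target / % | starting material / % |
|---|---|---|
| 5.00 | 5.1 | 96.9 |
| 12.0 | 6.8 | 93.4 |
| 25.0 | 13.3 | 86.2 |
| 60.0 | 20.1 | 80.2 |

(scatter of a reading: 1 percentage point)

- beta: at 10 h take out 90% of the target then present, then wait 3.0 h
- eta: at 10 h add free catalyst, 50.0% of the amount charged, then wait 3.0 h
- theta: change nothing and wait 3.0 h more
- alpha: at 10 h add partner, 50.0% of the amount charged, then wait 3.0 h
- epsilon: at 10 h raise the temperature by 25 K, then wait 3.0 h

- target, in percent of the starting material first charged, at 10 h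
- the option that brings most further target ("none" if no option brings more than 2 percentage points) (beta / eta / theta / alpha / epsilon / none)
- target present, with what was taken out counted in, in percent of the starting material first charged, after beta
- target present, with what was taken out counted in, in percent of the starting material first charged, after theta

- removed target is counted in
- the analysis behind the earlier runs scatters by 1 percentage point, standard deviation
- additions bring no volume worth counting

We draw Monday's curve first. The opening reading gives a mean slope of 0.379 h⁻¹, as a fraction of the charge. Drawn straight, that slope meets the level at 0.828 h, so we put the knee there, and the reading at 1.33 h already stands at 31.9%. Beyond the knee the line runs flat, with 67.1% of the starting material still free at 8.00 h, so lack of starting material does not explain the stop.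

Wednesday's flask, with 2 equiv of second substrate against 1 equiv, climbs at 0.319 h⁻¹ over its first 25.0 min, slower than Monday's. We read second substrate as a rival for what makes target.

Partner is not among the readings, and a dying catalyst could draw the same knee. We commit to partner all the same, as a judgement the readings do not prove. Its charge of 1.1 equiv in Monday's flask stands against 31.4% of target, so on this reading partner also goes some other way than into target. On this reading, control passes at the knee from the catalyst's speed to the partner's supply.

So we carry the partner's return, the level of target per equivalent of partner charged, which is 28.5% of the starting material per equivalent. Our reckoning keeps Monday's flask at the level at 10 h, and in that reckoning waiting, taking target out, fresh catalyst and heat leave it there. Alpha adds 0.550 equiv of partner, which at this return brings 16 points, against the margin of 2 points.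

The forecast gives 31.5% at 10 h, 31.7% after beta and 31.5% after theta, but it names eta: “Fresh catalyst should restart the reaction”. We name alpha, and there the two part.

The flask gives 32.9% at 10 h, and the best option is alpha.

    starting material + free catalyst ⇌ catalyst intermediate A (K = 4.97 M⁻¹, k = 48.6 M⁻¹ min⁻¹, Ea = 58.0 kJ mol⁻¹, ΔH = 12.0 kJ mol⁻¹)
    partner + catalyst intermediate A → free catalyst + target (k = 16.0 M⁻¹ min⁻¹, Ea = 40.0 kJ mol⁻¹)
    second substrate + free catalyst ⇌ catalyst intermediate B (K = 2.80 M⁻¹, k = 2820 M⁻¹ min⁻¹, Ea = 50.0 kJ mol⁻¹, ΔH = −79.0 kJ mol⁻¹)
    partner + catalyst intermediate B → free catalyst + second product (k = 17.8 M⁻¹ min⁻¹, Ea = 63.0 kJ mol⁻¹)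
    2 catalyst intermediate A ⇌ resting dimer, settled at all times (K = 403 M⁻¹, ΔH = −33.0 kJ mol⁻¹)
    partner → decomposed reagent (k = 0.0136 min⁻¹, Ea = 103 kJ mol⁻¹)
    (constants at 25 °C)

Partner, the limiting reagent, stands at 0% free at 10.0 h, with 66.9% of the starting material still free. Alpha brings 18 points where the return gave 16 points, while eta brings 0 points. In the neighbour flask charged with 2.80 equiv of partner, the return gives 79.8%, and that flask holds 77.4% of target at 10.0 h.

The data come from a simulation with constants of no real substance, and the scatter is random.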